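**Retrosynthetic overview**

1. Selaginellin U ⇐ (BBr3: four O–Me cleavages, loss of water at C7) tetramethyl triarylcarbinol ⇐ 4-MeOC6H4Li + 2-alkynylbenzophenone (C7 ketone) ⇐ Sonogashira coupling at C6 of an aryl triflate (C6–C8 bond).
2. The triflate comes from a 2-hydroxybenzophenone that already is ring A with its C6 oxygen; this phenol is the DDQ dehydrogenation product of a 2-aroylcyclohex-4-enone, so ring A is aromatized late.
3. Feature used: in ring A (C1 methyl, C4 anisyl, C5 bearing C7, C6 bearing the alkyne C8≡C9) only C2 and C3 carry hydrogen, so the C2=C3 bond is made by ring-closing metathesis of two vinyl groups sitting on C1 and C4 of an open-chain diketo 1,7-diene.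
4. The diene comes from C-acylation (C5–C6) of 1,3-bis(4-methoxyphenyl)pent-4-en-1-one with 2-methylbut-3-enoyl chloride; that ketone from vinyl cuprate 1,4-addition (C3–C4) to 4,4'-dimethoxychalcone, itself an aldol condensation product (C4–C5).
5. Ring order: the anisyl rings are bought; ring A is the only ring built (closed in step 5, aromatized in step 6); the cyclohexadienone ring is an anisyl ring unmasked in the last step.

Key step: step 5

Remark: compounds 6 to 10 are racemic and, where they hold more than one stereocentre, mixtures of diastereomers; every stereocentre is removed in step 6 and the target is achiral, so none is controlled. β-Diketones are drawn as diketo tautomers.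

**Route**

Step 1
Reactants: 1 4-methoxyacetophenone; 2 4-methoxybenzaldehyde
Product: 4 (E)-1,3-bis(4-methoxyphenyl)prop-2-en-1-one, via aldol adduct 3 (not isolated)
Conditions: NaOH (cat.), EtOH–H2O, rt
Reagents that add atoms: none
Why: Claisen–Schmidt condensation, in which the methyl ketone enolate adds to the non-enolizable aldehyde and the aldol adduct loses water to the conjugated E-enone, which should crystallize from the medium.

Step 2
Reactants: 4 (E)-1,3-bis(4-methoxyphenyl)prop-2-en-1-one; 5 vinylmagnesium bromide
Product: 6 1,3-bis(4-methoxyphenyl)pent-4-en-1-one (racemic)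
Conditions: CH2=CHMgBr (1.5 equiv), CuBr·SMe2 (10 mol %), THF, −40 → −10 °C; then 1 M HCl
Reagents that add atoms: none
Why: Copper-catalysed conjugate (1,4) addition of a vinyl Grignard reagent to an aryl enone, in which the vinylcuprate formed in the flask attacks the β-carbon in preference to the carbonyl and the magnesium enolate is protonated on work-up; the new stereocentre (the later C4 of ring A) forms racemic and is erased in step 6.

Step 3
Reactants: 7 2-methylbut-3-enoic acid (racemic)
Product: 8 2-methylbut-3-enoyl chloride (racemic, used at once as its CH2Cl2 solution)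
Conditions: (COCl)2 (1.1 equiv), DMF (cat.), CH2Cl2, 0 °C → rt
Reagents that add atoms: oxalyl chloride, O=C(Cl)C(=O)Cl
Why: Acid chloride formation through the DMF-derived chloroiminium catalyst, run without base at or below room temperature so that the β,γ C=C should stay out of conjugation, the by-products being gases.

Step 4
Reactants: 6 1,3-bis(4-methoxyphenyl)pent-4-en-1-one; 8 2-methylbut-3-enoyl chloride
Product: 9 1-(4-methoxyphenyl)-2-[1-(4-methoxyphenyl)prop-2-enyl]-4-methylhex-5-ene-1,3-dione (mixture of diastereomers)
Conditions: MgBr2·OEt2 (2.5 equiv), 8 (1.3 equiv), CH2Cl2, 0 °C; i-Pr2NEt (3 equiv) added slowly, 0 °C → rt; then cold 1 M HCl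
Reagents that add atoms: none
Why: Magnesium-mediated soft enolization and C-acylation (crossed Claisen-type acylation of a ketone), in which MgBr2 activates the aryl ketone for enolization by the amine, the magnesium enolate is acylated on carbon and the product is held as its chelated magnesium β-diketonate, which favours C- over O-acylation and shields the β,γ-unsaturated acyl unit from deconjugation until the cold acid quench; the new stereocentres form without control.

Step 5
Reactants: 9 1-(4-methoxyphenyl)-2-[1-(4-methoxyphenyl)prop-2-enyl]-4-methylhex-5-ene-1,3-dione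
Product: 10 2-(4-methoxybenzoyl)-3-(4-methoxyphenyl)-6-methylcyclohex-4-en-1-one (mixture of diastereomers)
Conditions: second-generation Grubbs catalyst RuCl2(=CHPh)(PCy3)(H2IMes) (5 mol %), 1,4-benzoquinone (10 mol %), CH2Cl2 (0.01 M), 40 °C
Reagents that add atoms: none
Why: The ruthenium benzylidene exchanges onto one of the two terminal vinyl groups, the tethered second vinyl group adds to the new alkylidene to give a ruthenacyclobutane, and cycloreversion closes ring A at C2=C3 with release of ethene (ring-closing olefin metathesis). The closest known reaction type is the closure of octa-1,7-dien-4-ones to cyclohex-3-enones that are aromatized afterwards (metathesis–aromatization benzannulation). The one ring formed is six-membered and closes by intramolecular [2+2] cycloaddition and cycloreversion between the two monosubstituted alkenes of the 1,7-diene, the three substituents on the tether (methyl, aroyl, aryl) favouring the folded conformer. No stereocentre is created, and the three existing ones are carried as a mixture because step 6 removes them all. The step needs cyclization to win over oligomerization and over ruthenium hydride-mediated migration of the C1 vinyl group into conjugation with the ketone: dilution and the fast six-ring closure should secure the first, the benzoquinone additive the second, and the substrate offers the catalyst no other alkene or alkyne.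

Step 6
Reactants: 10 2-(4-methoxybenzoyl)-3-(4-methoxyphenyl)-6-methylcyclohex-4-en-1-one
Product: 11 [2-hydroxy-6-(4-methoxyphenyl)-3-methylphenyl](4-methoxyphenyl)methanone
Conditions: DDQ (1.1 equiv), 1,4-dioxane, rt
Reagents that add atoms: none
Why: Dehydrogenative aromatization with DDQ, in which the β-diketone enol of 10 is a cyclohexa-1,4-dienol whose C4–H (benzylic and doubly allylic) is taken as hydride and whose C1 proton is then lost, giving a phenol that is stabilized by the hydrogen bond to the aroyl oxygen and should resist further oxidation by one equivalent of the quinone.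

Step 7
Reactants: 11 [2-hydroxy-6-(4-methoxyphenyl)-3-methylphenyl](4-methoxyphenyl)methanone
Product: 12 2-(4-methoxybenzoyl)-3-(4-methoxyphenyl)-6-methylphenyl trifluoromethanesulfonate
Conditions: Tf2O (1.3 equiv), pyridine (3 equiv), CH2Cl2, 0 °C → rt
Reagents that add atoms: trifluoromethanesulfonic anhydride, O=S(=O)(OS(=O)(=O)C(F)(F)F)C(F)(F)F
Why: Aryl triflate formation (O-sulfonylation of a phenol), in which pyridine opens the intramolecular hydrogen bond and the phenoxide attacks the anhydride while the ketone and the methyl ethers stay untouched.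

Step 8
Reactants: 12 2-(4-methoxybenzoyl)-3-(4-methoxyphenyl)-6-methylphenyl trifluoromethanesulfonate; 13 4-ethynylanisole
Product: 14 [6-(4-methoxyphenyl)-2-[(4-methoxyphenyl)ethynyl]-3-methylphenyl](4-methoxyphenyl)methanone
Conditions: 13 (1.5 equiv), PdCl2(PPh3)2 (5 mol %), CuI (10 mol %), Et3N (3 equiv), DMF, 80 °C
Reagents that add atoms: none
Why: Sonogashira coupling, in which oxidative addition into the C6–OTf bond is helped by the ortho aroyl group and the copper acetylide of 13 delivers the C8≡C9 unit, the diaryl ketone and the ethers being spectators.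

Step 9
Reactants: 14 [6-(4-methoxyphenyl)-2-[(4-methoxyphenyl)ethynyl]-3-methylphenyl](4-methoxyphenyl)methanone; 15 4-bromoanisole
Product: 17 [6-(4-methoxyphenyl)-2-[(4-methoxyphenyl)ethynyl]-3-methylphenyl]bis(4-methoxyphenyl)methanol, via 4-methoxyphenyllithium 16 (not isolated)
Conditions: 15 (3 equiv), n-BuLi (3 equiv), THF, −78 °C; then 14, −78 → 0 °C; then H2O at 0 °C
Reagents that add atoms: none
Why: Bromine–lithium exchange followed by 1,2-addition of the aryllithium to a non-enolizable diaryl ketone, the small and reactive aryllithium being expected to reach the hindered carbonyl while the diaryl alkyne is inert and the cold quench keeps the tertiary lithium alkoxide from adding to the neighbouring alkyne; the carbinol carbon bears two identical anisyl groups and is no stereocentre.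

Step 10
Reactants: 17 [6-(4-methoxyphenyl)-2-[(4-methoxyphenyl)ethynyl]-3-methylphenyl]bis(4-methoxyphenyl)methanol
Product: 19 Selaginellin U, via tetraphenol carbinol 18 (not isolated)
Conditions: BBr3 (10 equiv), CH2Cl2, −78 → 0 °C; then H2O
Reagents that add atoms: none
Why: Lewis acid cleavage of aryl methyl ethers with BBr3 (global demethylation), in which the four methyl groups leave as bromomethane and the p-hydroxyphenyl-substituted triarylcarbinol ionizes to a stabilized triarylcarbenium ion that loses a phenolic proton, so that water is lost and the para-quinone methide forms; the product is achiral and its exocyclic C=C has no configuration.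

**Compound list**

1 | 4-methoxyacetophenone | CC(=O)c1ccc(OC)cc1 | starting material
2 | 4-methoxybenzaldehyde | COc1ccc(C=O)cc1 | starting material
3 | 3-hydroxy-1,3-bis(4-methoxyphenyl)propan-1-one (aldol adduct, racemic, not isolated) | COc1ccc(C(O)CC(=O)c2ccc(OC)cc2)cc1 | intermediate
4 | (E)-1,3-bis(4-methoxyphenyl)prop-2-en-1-one (4,4'-dimethoxychalcone) | COc1ccc(/C=C/C(=O)c2ccc(OC)cc2)cc1 | intermediate
5 | vinylmagnesium bromide (THF solution) | C=C[Mg]Br | starting material
6 | 1,3-bis(4-methoxyphenyl)pent-4-en-1-one (racemic) | C=CC(CC(=O)c1ccc(OC)cc1)c1ccc(OC)cc1 | intermediate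
7 | 2-methylbut-3-enoic acid (racemic) | C=CC(C)C(=O)O | starting material
8 | 2-methylbut-3-enoyl chloride (racemic) | C=CC(C)C(=O)Cl | intermediate
9 | 1-(4-methoxyphenyl)-2-[1-(4-methoxyphenyl)prop-2-enyl]-4-methylhex-5-ene-1,3-dione (mixture of diastereomers) | C=CC(C)C(=O)C(C(=O)c1ccc(OC)cc1)C(C=C)c1ccc(OC)cc1 | intermediate
10 | 2-(4-methoxybenzoyl)-3-(4-methoxyphenyl)-6-methylcyclohex-4-en-1-one (mixture of diastereomers) | O=C1C(C)C=CC(c2ccc(OC)cc2)C1C(=O)c1ccc(OC)cc1 | intermediate
11 | [2-hydroxy-6-(4-methoxyphenyl)-3-methylphenyl](4-methoxyphenyl)methanone | Cc1ccc(-c2ccc(OC)cc2)c(C(=O)c2ccc(OC)cc2)c1O | intermediate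
12 | 2-(4-methoxybenzoyl)-3-(4-methoxyphenyl)-6-methylphenyl trifluoromethanesulfonate | Cc1ccc(-c2ccc(OC)cc2)c(C(=O)c2ccc(OC)cc2)c1OS(=O)(=O)C(F)(F)F | intermediate
13 | 4-ethynylanisole | C#Cc1ccc(OC)cc1 | starting material
14 | [6-(4-methoxyphenyl)-2-[(4-methoxyphenyl)ethynyl]-3-methylphenyl](4-methoxyphenyl)methanone | Cc1ccc(-c2ccc(OC)cc2)c(C(=O)c2ccc(OC)cc2)c1C#Cc1ccc(OC)cc1 | intermediate
15 | 4-bromoanisole | COc1ccc(Br)cc1 | starting material
16 | 4-methoxyphenyllithium (not isolated) | [Li]c1ccc(OC)cc1 | intermediate
17 | [6-(4-methoxyphenyl)-2-[(4-methoxyphenyl)ethynyl]-3-methylphenyl]bis(4-methoxyphenyl)methanol | Cc1ccc(-c2ccc(OC)cc2)c(C(O)(c2ccc(OC)cc2)c2ccc(OC)cc2)c1C#Cc1ccc(OC)cc1 | intermediate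
18 | [6-(4-hydroxyphenyl)-2-[(4-hydroxyphenyl)ethynyl]-3-methylphenyl]bis(4-hydroxyphenyl)methanol (tetraphenol carbinol, not isolated) | Cc1ccc(-c2ccc(O)cc2)c(C(O)(c2ccc(O)cc2)c2ccc(O)cc2)c1C#Cc1ccc(O)cc1 | intermediate
19 | Selaginellin U, 4-{[6-(4-hydroxyphenyl)-2-[(4-hydroxyphenyl)ethynyl]-3-methylphenyl](4-hydroxyphenyl)methylidene}cyclohexa-2,5-dien-1-one | Cc1ccc(-c2ccc(O)cc2)c(C(=C2C=CC(=O)C=C2)c2ccc(O)cc2)c1C#Cc1ccc(O)cc1 | target

**Step count**

Total: 10 steps. Longest linear sequence: 9 steps (steps 1, 2 and 4 to 10, from 1 and 2); step 3 is a one-step branch.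

**Steps most likely to fail**

Step 4 (C-acylation). The β-branched ketone may enolize slowly, so that the acid chloride is lost through its ketene. The hindered enolate may be acylated on oxygen. The vinyl C=C of the new acyl unit may migrate into conjugation under the amine base. The fallback sets out from 1 and returns at 9, bringing in the sensitive acyl unit on an unhindered enolate and building the C3–C4 bond last. The lithium enolate of 1 (LiN(SiMe3)2, toluene–THF, 0 °C, two equivalents of enolate per acid chloride) is acylated with 8 to give 1-(4-methoxyphenyl)-4-methylhex-5-ene-1,3-dione F1. Knoevenagel condensation of F1 with 2 (ethylenediammonium diacetate cat., CH2Cl2, 4 Å sieves, rt) should give 2-[(4-methoxyphenyl)methylidene]-1-(4-methoxyphenyl)-4-methylhex-5-ene-1,3-dione F2. CuBr·SMe2-catalysed 1,4-addition of 5 to F2 (THF, −40 °C, then cold 1 M HCl) then gives 9.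

Step 5 (ring-closing metathesis). The chelating β-diketone may bind and slow the ruthenium catalyst. A ruthenium hydride may move the C1 vinyl group into conjugation before closure. A poorly folded chain may react intermolecularly. The fallback sets out from 9 and returns at 10, with the diketone masked and locked in the planar enol geometry that holds the two vinyl-bearing carbons side by side. BF3·OEt2 (CH2Cl2, rt) converts 9 into its boron difluoride β-diketonate F3. The same ruthenium catalyst (CH2Cl2, 40 °C) closes F3 to the bicyclic boron difluoride chelate of the enol of 10 F4. Hydrolysis of F4 (NaOAc, aqueous EtOH, 60 °C) releases 10.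

Step 8 (Sonogashira coupling). Oxidative addition and transmetalation at the triflate flanked by methyl and aroyl groups may be slow, so that copper-mediated oxidative dimerization of the alkyne and base-induced cleavage of the triflate back to 11 take over. The fallback sets out from 13 and returns at 14, using a copper-free and base-free coupling. Compound 13 is lithiated (n-BuLi, THF, −78 °C) and stannylated with n-Bu3SnCl to give tributyl[(4-methoxyphenyl)ethynyl]stannane F5. Stille coupling of F5 with 12 (Pd(PPh3)4, LiCl, 1,4-dioxane, 100 °C) then gives 14.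

Further compounds
F1 | step 4 | 1-(4-methoxyphenyl)-4-methylhex-5-ene-1,3-dione (racemic) | C=CC(C)C(=O)CC(=O)c1ccc(OC)cc1
F2 | step 4 | 2-[(4-methoxyphenyl)methylidene]-1-(4-methoxyphenyl)-4-methylhex-5-ene-1,3-dione (E/Z mixture) | C=CC(C)C(=O)C(=Cc1ccc(OC)cc1)C(=O)c1ccc(OC)cc1
F3 | step 5 | boron difluoride β-diketonate of 9, 4-(but-3-en-2-yl)-2,2-difluoro-6-(4-methoxyphenyl)-5-[1-(4-methoxyphenyl)prop-2-enyl]-1,3,2-dioxaborinine | C=CC(C)C1=[O+][B-](F)(F)OC(c2ccc(OC)cc2)=C1C(C=C)c1ccc(OC)cc1
F4 | step 5 | boron difluoride chelate of the enol of 10 (dioxaborinine fused to the cyclohexadiene ring) | CC1C=CC(c2ccc(OC)cc2)C2=C(c3ccc(OC)cc3)O[B-](F)(F)[O+]=C12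
F5 | step 8 | tributyl[(4-methoxyphenyl)ethynyl]stannane | CCCC[Sn](CCCC)(CCCC)C#Cc1ccc(OC)cc1
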